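## Structural features

The target is a dimer of two 2-(4-hydroxyphenyl)chromane-3,4,7,8-tetrol (flavan-3,4-diol) units, each with a pyrogallol-type ring A fused to a dihydropyran ring C (O1, C2, C3, C4, C4a, C8a) that carries the 4-hydroxyphenyl ring B at C2. The units are joined by a single C6–C6′ biaryl bond between the two rings A; this axis has only O7 and O7′ as ortho substituents and is taken as freely rotating. Each ring C holds three contiguous stereocentres: unit 1 is 2R,3R,4R (2,3-cis-3,4-cis, all substituents on one face) and unit 2 is 2R,3R,4S (2,3-cis-3,4-trans). The halves therefore differ only at C4, and the molecule is one stereocentre away from C2 symmetry. The fragile groups are the C4 carbinols (benzylic and para to O7, so they ionise with acid and can be lost on hydrogenolysis), the benzylic C2–O1 ether, the less stable 2,3-cis arrangement and the air-sensitive 7,8-catechols. The real difficulty is to set 2,3-cis in both units and then give two otherwise equivalent halves opposite C4 configurations. The key step uses the fact that C3 and C4 are neighbouring oxygen-bearing carbons of ring C lying between the benzylic C2 and ring A: they can be joined as an enol ether double bond C3=C4, which closes ring C with C2 already in place and is oxygenated afterwards.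

## Logic of the disconnections

15 ⇒ 14. The eight O–CH2Ph bonds (six aryl ethers, two alkyl ethers at O3 and O3′) are cut. The oxidisable polyphenol is thus unmasked only in the last operation, and every earlier intermediate is a neutral, chromatographable ether. The forward cleavage must spare the benzylic C4–O and C2–O1 bonds.

14 ⇒ 13 ⇒ 12. The C4–H bond of unit 1 is cut back to a ketone, and the ketone is traced to the C4 epimer. This removes the only difference between the halves, so 12 is C2-symmetric. The forward reduction needs hydride delivery anti to O3. The forward oxidation meets two equivalent, electronically insulated carbinols and can only be statistical. This is accepted because 12 is recovered and recycled; telling O3 from O3′ by protecting groups would require an unsymmetrical biaryl and several further steps.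

12 ⇒ 10. In each unit the C4–O and C3–H bonds are cut, leaving the C3=C4 enol ether. Four stereocentres disappear at once, and the only remaining ones are the two C2 centres. The forward addition must be syn, on the face opposite the C2 aryl, with the heteroatom at C4.

10 ⇒ 9. Both C3=C4 bonds are cut (ring-closing metathesis). Both rings C open, leaving a biaryl with two styrenes and two 2-benzyloxyallyl ethers whose stereocentres are isolated ether carbons. The forward step must close onto 1,1-disubstituted enol ethers without double-bond migration.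

9 ⇒ 8. The four C=CH2 bonds are cut back to C=O, two formyl groups and two benzyl esters. One reagent then builds both kinds of alkene, and the ester alkoxy group supplies the benzyl group on O3. The olefination must be non-basic, because C2–H is acidic.

8 ⇒ 5 + 7. Both O1–C2 ether bonds are cut. This separates the achiral biaryl core from the only chiral building block, so the C2 configuration is bought and not made. The forward etherification must proceed with clean inversion, twice.

5 ⇒ 3 + 4. The C6–C6′ bond is cut between two halves that differ only in the group on the later C6, bromine in one and a pinacol boronate in the other. The biaryl problem is thereby reduced to one monomer series. The forward cross-coupling must tolerate a free phenol and an aldehyde in both partners.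

4 ⇒ 3. The C–B bond is cut back to the C–Br bond, so that both coupling partners come from one compound. The forward borylation must stop at the boronate and must not start the coupling.

3 ⇒ 2 ⇒ 1. The C–Br bond and two O–benzyl bonds are cut. The demands are bromination para to the free hydroxyl and alkylation that leaves the chelated hydroxyl (the later O1) free.

7 ⇒ 6. The ester and phenol O–benzyl bonds are cut. The secondary carbinol and its configuration must stay untouched.

## Other disconnections considered

Alternative 1: The cut removes ring A of unit 2 through the bonds C8a′–C8′, C7′–C6′ and C8a′–C4a′. Unit 1 is then complete, with its 3,4-cis diol locked as a cyclic carbonate, and carries an α-diazo enone chain at C6 (A1). In the forward direction A1 would be irradiated with di-tert-butoxyethyne A2. Wolff rearrangement with alkenyl migration gives an aryl vinyl ketene, which adds to the alkyne in a [2+2] sense. Heating opens the four-membered ring, and a six-electron electrocyclisation with tautomerisation gives the phenol A3. A3 has tert-butoxy groups at C7′ and C8′, a free hydroxyl at C8a′ and a dimethyl acetal at C4a′ as the handle for ring C of unit 2.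
- In favour: the substitution pattern of the new ring is fixed by the mechanism, and the C8a′ hydroxyl is freed exactly where O1′ is needed.
- Better than the chosen plan on one point: the two units are made at different times, so C4 and C4′ never have to be told apart on a symmetric intermediate.
- Against: unit 1 must first be made in full by other chemistry, and ring C of unit 2, with three stereocentres, must then be built on this advanced intermediate. The photolysis must spare a carbonate and several benzylic ethers in a strongly absorbing molecule. The tert-butyl ethers later need acid, which the C4 carbinols tolerate badly.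
- Comparison: structurally the chosen plan uses the near-symmetry and forms both rings C in one operation, while this alternative treats the halves separately. Mechanistically the pericyclic cascade is regiospecific and at least the equal of metathesis in predictability. In step economy it is clearly longer, because ring C has to be made twice by different routes.

Alternative 2: The cut is at both C4–C4a bonds. The precursor is the biaryl dibromide A4, in which each O1 carries the acyl group of an acetonide-protected 2,3-dihydroxy-3-arylpropanoic acid and each C4a carries bromine. Bromine–lithium exchange with tBuLi at low temperature would trigger two acyl shifts from O1 to C4a (anionic ortho-Fries shifts). The product is the bis(2-hydroxyaryl ketone) A5, with both C4–C4a bonds made and both C8a phenols free.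
- Equal to the chosen plan in convergence: it is a two-directional operation on a symmetric biaryl.
- Better on C3 control: the C2 and C3 configurations would be set together by a catalytic asymmetric dihydroxylation before the acyl group is attached, so the C3 configuration does not depend on facial selectivity on a finished ring. The acyl shift is also intramolecular and regiospecific.
- Against: the key step does not close ring C. As drawn, C2 of A5 already has the spatial arrangement of the target, so the phenol would have to replace the C2 oxygen with net retention, at a 4-alkoxybenzylic carbon and in the less stable 2,3-cis sense. The aryllithium also sits next to an ester with an α-alkoxy stereocentre, so β-elimination and epimerisation at C3 are competing processes.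
- Only equal on the symmetry problem: the two C4 ketones of A5 are equivalent, so reducing them to opposite configurations meets the same difficulty as the chosen plan.
- Step economy: comparable up to the key step, longer after it (acetonide removal, ring closure, differentiated reduction).

Alternative 3: The cut is at both C4–O bonds of a preformed 6,6′-linked bis(2,3-cis-flavan-3-ol) A6 with C4 methylene groups, whose O3 groups differ (tert-butyl carbonate in unit 1, silyl ether in unit 2). DDQ would remove hydride from each C4, which is para to O7. The cation of unit 1 would be captured on the same face by the carbonyl oxygen of its C3 carbonate, with loss of the tert-butyl group, to give the cis-fused cyclic carbonate. The cation of unit 2 would be captured by acetic acid anti to the C3 silyl ether to give the trans acetate. The product is A7.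
- In favour: both C4 oxygens arrive late on intact rings by a reaction type that is well established for O-protected flavan-3-ols.
- Better than the chosen plan on C4 differentiation: the two C4 configurations are set in one step by neighbouring groups, with no statistical step.
- Equal in the final deprotection.
- Against: the different O3 groups demand an unsymmetrical biaryl, so two flavan-3-ol units must be made and cross-coupled; the symmetry problem is moved, not removed. Two hydride abstractions on one molecule, over-oxidation to the C4 ketone and capture of the unit 1 cation by acetic acid are competing processes. The 2,3-cis flavan-3-ol units still need their own C2 and C3 control.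
- Comparison: structurally both plans oxygenate C4 after ring C exists and rely on the C2 and C3 substituents to direct it. Mechanistically the alternative is cationic, and the chosen plan is a concerted syn addition. In step economy the chosen plan is shorter, because ring closure and C3/C4 functionalisation are done on both halves at once from one symmetric precursor.

Key step: step 8

Assumptions: (S)-4-hydroxymandelic acid is taken as available in enantiopure form. The C6–C6′ axis is taken as freely rotating, so no axial descriptor is needed. The batch of 3 is divided, one half being borylated in step 3 and the other half used as the bromide partner in step 4. The two units of 12 are equivalent; the unit oxidised in step 10 is called unit 1 from there on.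

## Route

Step 1
Reactants: 1 2,3,4-trihydroxybenzaldehyde
Product: 2 3,4-bis(benzyloxy)-2-hydroxybenzaldehyde
Conditions: BnBr (2.1 equiv), K2CO3 (2.2 equiv), DMF, 0 °C → rt
Reagents that add atoms: benzyl bromide, BrCc1ccccc1
Why: Williamson etherification; the C2 hydroxyl is held in a hydrogen bond to the formyl oxygen and is the least nucleophilic, so two equivalents of benzyl bromide should alkylate only O3 and O4 and leave the later O1 free.

Step 2
Reactants: 2 3,4-bis(benzyloxy)-2-hydroxybenzaldehyde
Product: 3 3,4-bis(benzyloxy)-5-bromo-2-hydroxybenzaldehyde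
Conditions: NBS (1.05 equiv), MeCN, 0 °C → rt, dark
Reagents that add atoms: N-bromosuccinimide, O=C1CCC(=O)N1Br
Why: Electrophilic aromatic bromination; C5 is para to the free hydroxyl, ortho to the C4 benzyloxy group and meta to the formyl group, whereas C6 is ortho to the formyl group, so bromine should enter at C5, the later C6 of the flavan.

Step 3
Reactants: 3 3,4-bis(benzyloxy)-5-bromo-2-hydroxybenzaldehyde
Product: 4 3,4-bis(benzyloxy)-2-hydroxy-5-(4,4,5,5-tetramethyl-1,3,2-dioxaborolan-2-yl)benzaldehyde
Conditions: B2pin2 (1.2 equiv), PdCl2(dppf) (5 mol %), KOAc (3 equiv), 1,4-dioxane, 85 °C (one half of the batch of 3)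
Reagents that add atoms: bis(pinacolato)diboron, CC1(C)OB(OC1(C)C)B1OC(C)(C)C(C)(C)O1
Why: Miyaura borylation; zerovalent palladium inserts into the C–Br bond, acetate-assisted transmetalation with the diboron and reductive elimination give the aryl pinacol boronate, and the weak base KOAc tolerates the free phenol and the aldehyde and should keep the boronate from coupling with unreacted bromide at this stage.

Step 4
Reactants: 3 3,4-bis(benzyloxy)-5-bromo-2-hydroxybenzaldehyde; 4 3,4-bis(benzyloxy)-2-hydroxy-5-(4,4,5,5-tetramethyl-1,3,2-dioxaborolan-2-yl)benzaldehyde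
Product: 5 2,2',3,3'-tetrakis(benzyloxy)-4,4'-dihydroxy-[1,1'-biphenyl]-5,5'-dicarbaldehyde
Conditions: 3 (1.0 equiv), 4 (1.1 equiv), PdCl2(dppf) (5 mol %), aq K2CO3 (3 equiv), 1,4-dioxane, 85 °C, degassed
Reagents that add atoms: none
Why: Suzuki–Miyaura cross-coupling of the bromide 3 with the boronate 4; the carbonate activates the boronate for transmetalation, both partners tolerate the free phenol and the aldehyde, and the new C–C bond has only two ortho substituents, so reductive elimination should be unhindered and the symmetric biaryl results whichever partner is in excess.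

Step 5
Reactants: 6 (S)-4-hydroxymandelic acid
Product: 7 benzyl (2S)-2-[4-(benzyloxy)phenyl]-2-hydroxyacetate
Conditions: BnBr (2.1 equiv), K2CO3 (2.2 equiv), DMF, 0 °C → rt
Reagents that add atoms: benzyl bromide, BrCc1ccccc1
Why: Carboxylate and phenoxide alkylation (Williamson type); carbonate deprotonates only the acid and the phenol, so the secondary carbinol and its S configuration are not involved, and the benzyl ester is chosen because its alkoxy group later becomes the benzyl enol ether at O3.

Step 6
Reactants: 5 2,2',3,3'-tetrakis(benzyloxy)-4,4'-dihydroxy-[1,1'-biphenyl]-5,5'-dicarbaldehyde; 7 benzyl (2S)-2-[4-(benzyloxy)phenyl]-2-hydroxyacetate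
Product: 8 dibenzyl (2R,2'R)-2,2'-{[2,2',3,3'-tetrakis(benzyloxy)-5,5'-diformyl-[1,1'-biphenyl]-4,4'-diyl]bis(oxy)}bis{2-[4-(benzyloxy)phenyl]acetate}
Conditions: 7 (2.6 equiv), PPh3, DIAD, THF, 0 °C → rt
Reagents that add atoms: none
Why: Mitsunobu etherification; the phenol oxygen displaces the oxyphosphonium group in an SN2 step with inversion, S in 7 to R in 8, which is the C2 configuration of both flavan units, and the acidic salicylaldehyde-type phenol is a good pronucleophile under neutral conditions that spare the acidic C2–H. Any stereochemical leakage at one site ends up in the R,S (meso-type) diastereomer, which should be separable.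

Step 7
Reactants: 8 dibenzyl (2R,2'R)-2,2'-{[2,2',3,3'-tetrakis(benzyloxy)-5,5'-diformyl-[1,1'-biphenyl]-4,4'-diyl]bis(oxy)}bis{2-[4-(benzyloxy)phenyl]acetate}
Product: 9 2,2',3,3'-tetrakis(benzyloxy)-4,4'-bis{[(1R)-2-(benzyloxy)-1-[4-(benzyloxy)phenyl]prop-2-en-1-yl]oxy}-5,5'-divinyl-1,1'-biphenyl
Conditions: Cp2TiMe2 (10–12 equiv), toluene/THF, 65–70 °C, dark; filtration through basic alumina (Et3N in eluent)
Reagents that add atoms: dimethyltitanocene Cp2TiMe2, [CH3-].[CH3-].[cH-]1cccc1.[cH-]1cccc1.[Ti+4]
Why: Petasis methylenation; thermolysis of Cp2TiMe2 gives Cp2Ti=CH2, which converts aldehydes and esters alike into terminal alkenes through oxatitanacyclobutanes, and the reagent is non-basic, so the stereocentre next to the ester should survive while the benzyl ester oxygen becomes the enol ether oxygen. Carrying out all four olefinations at once avoids a free 2-vinylphenol and a basic phosphorus ylide.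

Step 8
Reactants: 9 2,2',3,3'-tetrakis(benzyloxy)-4,4'-bis{[(1R)-2-(benzyloxy)-1-[4-(benzyloxy)phenyl]prop-2-en-1-yl]oxy}-5,5'-divinyl-1,1'-biphenyl
Product: 10 (2R,2'R)-3,3',7,7',8,8'-hexakis(benzyloxy)-2,2'-bis[4-(benzyloxy)phenyl]-2H,2'H-6,6'-bichromene
Conditions: RuCl2(H2IMes)(PCy3)(=CHPh) (second-generation Grubbs catalyst, 2 × 7.5 mol %), 1,4-benzoquinone (20 mol %), toluene (0.005 M), 80 °C, Ar sparge
Reagents that add atoms: none
Why: Ring-closing olefin metathesis. After loss of PCy3 the ruthenium benzylidene exchanges with the monosubstituted styrene terminus (the 1,1-disubstituted, electron-rich enol ether is engaged far more slowly) to give an aryl-substituted alkylidene at C4; intramolecular [2+2] addition to the 2-benzyloxyallyl C=CH2 and cycloreversion of the ruthenacyclobutane form C3=C4 and release Ru=CH2, which re-enters the cycle with loss of ethene. Each event closes one six-membered ring C (O1, C2, C3, C4, C4a, C8a) from a 1,7-diene with both alkene carbons becoming endocyclic, and the two closures are independent and occur on separate halves of the biaryl. The closest known reaction type is the ring-closing metathesis of olefinic enol ethers to cyclic enol ethers and of 2-allyloxystyrenes to 2H-chromenes with second-generation ruthenium carbenes of the RuCl2(H2IMes)(PCy3)(=CHPh) type. No stereocentre is formed and C2 is a spectator. The step needs initiation at the styrene and not at the enol ether (which would give an inert alkoxycarbene), cyclisation in preference to intermolecular stilbene formation, and no migration of the new double bond to C2–C3, which would erase C2. These are secured by the substitution pattern (only the styrene is monosubstituted, the two styrenes are meta to the biaryl bond and cannot reach each other, and six-ring closure is fast), by high dilution with removal of ethene, and by a hydride scavenger under neutral conditions with no C3 carbonyl present.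

Step 9
Reactants: 10 (2R,2'R)-3,3',7,7',8,8'-hexakis(benzyloxy)-2,2'-bis[4-(benzyloxy)phenyl]-2H,2'H-6,6'-bichromene
Product: 12 (2R,2'R,3R,3'R,4S,4'S)-3,3',7,7',8,8'-hexakis(benzyloxy)-2,2'-bis[4-(benzyloxy)phenyl]-[6,6'-bichromane]-4,4'-diol, via bis(C4-borane) adduct 11 (not isolated)
Conditions: BH3·THF (6 equiv), THF, 0 °C → rt; then aq NaOH, H2O2 (30%), 0 °C → rt
Reagents that add atoms: hydrogen peroxide, OO
Why: Hydroboration–oxidation of a cyclic enol ether; boron adds to C4 (β to the enol ether oxygen and the less substituted carbon) and hydrogen to C3 in a syn four-centre addition on the face opposite the C2 aryl, and the C–B bonds are oxidised with retention. Hydrogen at C3 anti to the aryl leaves the benzyloxy group cis to it (2,3-cis), and the C4 oxygen, syn to that hydrogen, is trans to the benzyloxy group (3,4-trans, 4S) in both units.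

Step 10
Reactants: 12 (2R,2'R,3R,3'R,4S,4'S)-3,3',7,7',8,8'-hexakis(benzyloxy)-2,2'-bis[4-(benzyloxy)phenyl]-[6,6'-bichromane]-4,4'-diol
Product: 13 (2R,3S)-3,7,8-tris(benzyloxy)-2-[4-(benzyloxy)phenyl]-6-{(2R,3R,4S)-3,7,8-tris(benzyloxy)-2-[4-(benzyloxy)phenyl]-4-hydroxychroman-6-yl}chroman-4-one
Conditions: Dess–Martin periodinane (0.6 equiv), NaHCO3, CH2Cl2, 0 °C; chromatography on Et3N-deactivated silica; recovered 12 resubmitted
Reagents that add atoms: none
Why: Dess–Martin oxidation with less than one equivalent of oxidant; the two C4 carbinols are equivalent and electronically insulated, so a statistical distribution between unchanged 12, the wanted mono-ketone 13 and doubly oxidised material is expected, from which 13 is separated and 12 recycled. The buffered, non-basic medium should not epimerise the 2,3-cis C3 centre next to the new ketone.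

Step 11
Reactants: 13 (2R,3S)-3,7,8-tris(benzyloxy)-2-[4-(benzyloxy)phenyl]-6-{(2R,3R,4S)-3,7,8-tris(benzyloxy)-2-[4-(benzyloxy)phenyl]-4-hydroxychroman-6-yl}chroman-4-one
Product: 14 (2R,2'R,3R,3'R,4R,4'S)-3,3',7,7',8,8'-hexakis(benzyloxy)-2,2'-bis[4-(benzyloxy)phenyl]-[6,6'-bichromane]-4,4'-diol
Conditions: NaBH4, THF/EtOH, −40 °C → 0 °C
Reagents that add atoms: none
Why: Borohydride reduction of an α-alkoxy ketone; hydride should attack C4 anti to the pseudo-axial C3 benzyloxy group (polar Felkin–Anh and axial attack agree), so the new hydroxyl is cis to O3 and to the C2 aryl (4R), which is the net inversion of one C4. The carbinol of unit 2 is not touched.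

Step 12
Reactants: 14 (2R,2'R,3R,3'R,4R,4'S)-3,3',7,7',8,8'-hexakis(benzyloxy)-2,2'-bis[4-(benzyloxy)phenyl]-[6,6'-bichromane]-4,4'-diol
Product: 15 (2R,2'R,3R,3'R,4R,4'S)-2,2'-bis(4-hydroxyphenyl)-[6,6'-bichromane]-3,3',4,4',7,7',8,8'-octol
Conditions: H2 (1 atm), Pd(OH)2/C, THF/MeOH, rt; filtration and concentration under Ar
Reagents that add atoms: none
Why: Catalytic hydrogenolysis should cleave the six aryl benzyl ethers and the two alkyl benzyl ethers at O3 in one neutral operation; benzyl ethers are cleaved faster than the ring C–O bonds at C2 and C4, so the reaction is stopped at the calculated hydrogen uptake and the air-sensitive polyphenol is handled under argon.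

## Compound list

1 | 2,3,4-trihydroxybenzaldehyde | O=Cc1ccc(O)c(O)c1O | starting material
2 | 3,4-bis(benzyloxy)-2-hydroxybenzaldehyde | O=Cc1ccc(OCc2ccccc2)c(OCc2ccccc2)c1O | intermediate
3 | 3,4-bis(benzyloxy)-5-bromo-2-hydroxybenzaldehyde | O=Cc1cc(Br)c(OCc2ccccc2)c(OCc2ccccc2)c1O | intermediate
4 | 3,4-bis(benzyloxy)-2-hydroxy-5-(4,4,5,5-tetramethyl-1,3,2-dioxaborolan-2-yl)benzaldehyde (aryl pinacol boronate) | O=Cc1cc(B2OC(C)(C)C(C)(C)O2)c(OCc2ccccc2)c(OCc2ccccc2)c1O | intermediate
5 | 2,2',3,3'-tetrakis(benzyloxy)-4,4'-dihydroxy-[1,1'-biphenyl]-5,5'-dicarbaldehyde | O=Cc1cc(-c2cc(C=O)c(O)c(OCc3ccccc3)c2OCc2ccccc2)c(OCc2ccccc2)c(OCc2ccccc2)c1O | intermediate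
6 | (S)-4-hydroxymandelic acid, (2S)-2-hydroxy-2-(4-hydroxyphenyl)acetic acid | O[C@H](C(=O)O)c1ccc(O)cc1 | starting material
7 | benzyl (2S)-2-[4-(benzyloxy)phenyl]-2-hydroxyacetate | O[C@H](C(=O)OCc1ccccc1)c1ccc(OCc2ccccc2)cc1 | intermediate
8 | dibenzyl (2R,2'R)-2,2'-{[2,2',3,3'-tetrakis(benzyloxy)-5,5'-diformyl-[1,1'-biphenyl]-4,4'-diyl]bis(oxy)}bis{2-[4-(benzyloxy)phenyl]acetate} | O=Cc1cc(-c2cc(C=O)c(O[C@H](c3ccc(OCc4ccccc4)cc3)C(=O)OCc3ccccc3)c(OCc3ccccc3)c2OCc2ccccc2)c(OCc2ccccc2)c(OCc2ccccc2)c1O[C@H](c1ccc(OCc2ccccc2)cc1)C(=O)OCc1ccccc1 | intermediate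
9 | 2,2',3,3'-tetrakis(benzyloxy)-4,4'-bis{[(1R)-2-(benzyloxy)-1-[4-(benzyloxy)phenyl]prop-2-en-1-yl]oxy}-5,5'-divinyl-1,1'-biphenyl (key-step precursor) | C=Cc1cc(-c2cc(C=C)c(O[C@H](c3ccc(OCc4ccccc4)cc3)C(=C)OCc3ccccc3)c(OCc3ccccc3)c2OCc2ccccc2)c(OCc2ccccc2)c(OCc2ccccc2)c1O[C@H](c1ccc(OCc2ccccc2)cc1)C(=C)OCc1ccccc1 | intermediate
10 | (2R,2'R)-3,3',7,7',8,8'-hexakis(benzyloxy)-2,2'-bis[4-(benzyloxy)phenyl]-2H,2'H-6,6'-bichromene (key-step product) | c1(-c2cc3c(c(OCc4ccccc4)c2OCc2ccccc2)O[C@H](c2ccc(OCc4ccccc4)cc2)C(OCc2ccccc2)=C3)cc2c(c(OCc3ccccc3)c1OCc1ccccc1)O[C@H](c1ccc(OCc3ccccc3)cc1)C(OCc1ccccc1)=C2 | intermediate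
11 | 4,4'-diboranyl-3,3',7,7',8,8'-hexakis(benzyloxy)-2,2'-bis[4-(benzyloxy)phenyl]-6,6'-bichromane, each C4–B bond trans to the C2 aryl and to the C3 benzyloxy group (not isolated) | c1(-c2cc3c(c(OCc4ccccc4)c2OCc2ccccc2)O[C@H](c2ccc(OCc4ccccc4)cc2)[C@H](OCc2ccccc2)[C@H]3B)cc2c(c(OCc3ccccc3)c1OCc1ccccc1)O[C@H](c1ccc(OCc3ccccc3)cc1)[C@H](OCc1ccccc1)[C@H]2B | intermediate
12 | (2R,2'R,3R,3'R,4S,4'S)-3,3',7,7',8,8'-hexakis(benzyloxy)-2,2'-bis[4-(benzyloxy)phenyl]-[6,6'-bichromane]-4,4'-diol (2,3-cis-3,4-trans in both units) | c1(-c2cc3c(c(OCc4ccccc4)c2OCc2ccccc2)O[C@H](c2ccc(OCc4ccccc4)cc2)[C@H](OCc2ccccc2)[C@H]3O)cc2c(c(OCc3ccccc3)c1OCc1ccccc1)O[C@H](c1ccc(OCc3ccccc3)cc1)[C@H](OCc1ccccc1)[C@H]2O | intermediate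
13 | (2R,3S)-3,7,8-tris(benzyloxy)-2-[4-(benzyloxy)phenyl]-6-{(2R,3R,4S)-3,7,8-tris(benzyloxy)-2-[4-(benzyloxy)phenyl]-4-hydroxychroman-6-yl}chroman-4-one | c1(-c2cc3c(c(OCc4ccccc4)c2OCc2ccccc2)O[C@H](c2ccc(OCc4ccccc4)cc2)[C@H](OCc2ccccc2)[C@H]3O)cc2c(c(OCc3ccccc3)c1OCc1ccccc1)O[C@H](c1ccc(OCc3ccccc3)cc1)[C@H](OCc1ccccc1)C2=O | intermediate
14 | (2R,2'R,3R,3'R,4R,4'S)-3,3',7,7',8,8'-hexakis(benzyloxy)-2,2'-bis[4-(benzyloxy)phenyl]-[6,6'-bichromane]-4,4'-diol (unit 1 2,3-cis-3,4-cis, unit 2 2,3-cis-3,4-trans) | c1(-c2cc3c(c(OCc4ccccc4)c2OCc2ccccc2)O[C@H](c2ccc(OCc4ccccc4)cc2)[C@H](OCc2ccccc2)[C@H]3O)cc2c(c(OCc3ccccc3)c1OCc1ccccc1)O[C@H](c1ccc(OCc3ccccc3)cc1)[C@H](OCc1ccccc1)[C@@H]2O | intermediate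
15 | (2R,2'R,3R,3'R,4R,4'S)-2,2'-bis(4-hydroxyphenyl)-[6,6'-bichromane]-3,3',4,4',7,7',8,8'-octol (CNP0121763.1) | Oc1ccc([C@H]2Oc3c(cc(-c4cc5c(c(O)c4O)O[C@H](c4ccc(O)cc4)[C@H](O)[C@H]5O)c(O)c3O)[C@@H](O)[C@H]2O)cc1 | target

## Step count and least certain steps

Total step count: 12. Longest linear sequence: 11 steps (from 1 through steps 1–4 and 6–12); step 5 is a one-step branch.

Step 8 (key step). The likely failures are initiation at the 1,1-disubstituted enol ether, which ties the catalyst up as a stabilised alkoxycarbene; slow closure onto the hindered enol ether, so that intermolecular styrene coupling competes; and ruthenium hydride-mediated migration of the double bonds with loss of the C2 configuration. The fallback sets out from 8. The two formyl groups are methylenated chemoselectively with the Takai–Lombardo reagent (Zn, CH2Br2, TiCl4, THF/CH2Cl2), which does not olefinate esters, to give dibenzyl (2R,2'R)-2,2'-{[2,2',3,3'-tetrakis(benzyloxy)-5,5'-divinyl-[1,1'-biphenyl]-4,4'-diyl]bis(oxy)}bis{2-[4-(benzyloxy)phenyl]acetate} F1. This is closed by an olefinic-ester cyclisation with the titanium ethylidene reagent prepared from TiCl4, TMEDA, Zn, catalytic PbCl2 and CH3CHBr2: a titanium alkylidene formed at the styrene olefinates the benzyl ester carbonyl within the same half. The sequence bypasses 9 and comes back to the route at 10.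

Step 6. The likely failures are incomplete double etherification at a phenol flanked by formyl and benzyloxy groups, and partial loss of configuration through ionisation of the activated 4-benzyloxybenzylic carbinol. The fallback sets out from 3 (with 7). The Mitsunobu reaction is run on the monomer to give benzyl (2R)-2-[2,3-bis(benzyloxy)-4-bromo-6-formylphenoxy]-2-[4-(benzyloxy)phenyl]acetate F2, a smaller compound whose enantiomeric purity can be upgraded by crystallisation. Reductive homocoupling of two molecules of F2 with zerovalent nickel generated from NiCl2(PPh3)2, Zn and Et4NI in THF at 50 °C, under neutral conditions that should not touch the acidic C2–H, then forms the biaryl bond. Dimerisation of an enantioenriched monomer diverts the minor enantiomer into the separable R,S diastereomer. The sequence bypasses 4 and 5 and comes back to the route at 8.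

Step 9. The likely failures are insufficient facial selectivity in one unit (addition syn to the aryl would lead into the 2,3-trans series), elimination of the trans β-benzyloxy organoborane with loss of O3, and competing attachment of boron at C3. The fallback sets out from 10. Homogeneous hydrogenation of both enol ethers with [Ir(cod)(PCy3)(py)]PF6 and H2 in CH2Cl2, anti to the C2 aryl and without hydrogenolysis of benzyl ethers, gives (2R,2'R,3R,3'R)-3,3',7,7',8,8'-hexakis(benzyloxy)-2,2'-bis[4-(benzyloxy)phenyl]-6,6'-bichromane F3. Benzylic oxidation with DDQ in wet CH2Cl2 then removes hydride from each C4 (para to O7), and water adds anti to the pseudo-axial O3. The sequence comes back to the route at 12.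

Step 10. The likely failures are oxidation of both carbinols, which cannot be undone with the 3,4-trans configuration restored, and epimerisation of the 2,3-cis C3 centre of the keto unit during separation. The fallback sets out from 12. Statistical monosilylation (TBSCl, 1 equiv, imidazole, DMF) gives the mono-O4'-tert-butyldimethylsilyl ether of 12 F4; over-silylation is reversible with fluoride and unreacted 12 is recovered, so no material is lost. The single free carbinol is oxidised to completion with excess Dess–Martin periodinane to give the unit 1 ketone F5. Immediate NaBH4 reduction gives the 3,4-cis alcohol of unit 1 with the silyl ether still on unit 2, the O4'-tert-butyldimethylsilyl ether of 14 F6. TBAF in THF removes the silyl group, and the sequence comes back to the route at 14.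

Step 12. The likely failures are hydrogenolysis of the benzylic C4–O bonds (both para to a ring A oxygen) or of the C2–O1 bonds once the benzyl ethers are gone, and air oxidation of the catechols during isolation. The fallback sets out from 14. Both C4 hydroxyls are silylated (TBSOTf, 2,6-lutidine, CH2Cl2, −78 °C) to give the 4,4'-bis-O-tert-butyldimethylsilyl ether of 14 F7. Hydrogenolysis in EtOAc/THF over Pd/C, in which bulky benzylic silyl ethers should persist, gives the 4,4'-bis-O-tert-butyldimethylsilyl ether of 15 F8. Desilylation with Et3N·3HF in THF/MeCN under argon comes back to the route at 15.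

## Further compounds

F1 | step 8 | dibenzyl (2R,2'R)-2,2'-{[2,2',3,3'-tetrakis(benzyloxy)-5,5'-divinyl-[1,1'-biphenyl]-4,4'-diyl]bis(oxy)}bis{2-[4-(benzyloxy)phenyl]acetate} | C=Cc1cc(-c2cc(C=C)c(O[C@H](c3ccc(OCc4ccccc4)cc3)C(=O)OCc3ccccc3)c(OCc3ccccc3)c2OCc2ccccc2)c(OCc2ccccc2)c(OCc2ccccc2)c1O[C@H](c1ccc(OCc2ccccc2)cc1)C(=O)OCc1ccccc1
F2 | step 6 | benzyl (2R)-2-[2,3-bis(benzyloxy)-4-bromo-6-formylphenoxy]-2-[4-(benzyloxy)phenyl]acetate | O=Cc1cc(Br)c(OCc2ccccc2)c(OCc2ccccc2)c1O[C@H](c1ccc(OCc2ccccc2)cc1)C(=O)OCc1ccccc1
F3 | step 9 | (2R,2'R,3R,3'R)-3,3',7,7',8,8'-hexakis(benzyloxy)-2,2'-bis[4-(benzyloxy)phenyl]-6,6'-bichromane | c1(-c2cc3c(c(OCc4ccccc4)c2OCc2ccccc2)O[C@H](c2ccc(OCc4ccccc4)cc2)[C@H](OCc2ccccc2)C3)cc2c(c(OCc3ccccc3)c1OCc1ccccc1)O[C@H](c1ccc(OCc3ccccc3)cc1)[C@H](OCc1ccccc1)C2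
F4 | step 10 | mono-O4'-tert-butyldimethylsilyl ether of 12 (silyl ether on unit 2, free 3,4-trans carbinol on unit 1) | c1(-c2cc3c(c(OCc4ccccc4)c2OCc2ccccc2)O[C@H](c2ccc(OCc4ccccc4)cc2)[C@H](OCc2ccccc2)[C@H]3O[Si](C)(C)C(C)(C)C)cc2c(c(OCc3ccccc3)c1OCc1ccccc1)O[C@H](c1ccc(OCc3ccccc3)cc1)[C@H](OCc1ccccc1)[C@H]2O
F5 | step 10 | unit 1 (2R,3S)-chroman-4-one with O4'-tert-butyldimethylsilyl ether on unit 2 | c1(-c2cc3c(c(OCc4ccccc4)c2OCc2ccccc2)O[C@H](c2ccc(OCc4ccccc4)cc2)[C@H](OCc2ccccc2)[C@H]3O[Si](C)(C)C(C)(C)C)cc2c(c(OCc3ccccc3)c1OCc1ccccc1)O[C@H](c1ccc(OCc3ccccc3)cc1)[C@H](OCc1ccccc1)C2=O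
F6 | step 10 | O4'-tert-butyldimethylsilyl ether of 14 (unit 1 3,4-cis carbinol free) | c1(-c2cc3c(c(OCc4ccccc4)c2OCc2ccccc2)O[C@H](c2ccc(OCc4ccccc4)cc2)[C@H](OCc2ccccc2)[C@H]3O[Si](C)(C)C(C)(C)C)cc2c(c(OCc3ccccc3)c1OCc1ccccc1)O[C@H](c1ccc(OCc3ccccc3)cc1)[C@H](OCc1ccccc1)[C@@H]2O
F7 | step 12 | 4,4'-bis-O-tert-butyldimethylsilyl ether of 14 | c1(-c2cc3c(c(OCc4ccccc4)c2OCc2ccccc2)O[C@H](c2ccc(OCc4ccccc4)cc2)[C@H](OCc2ccccc2)[C@H]3O[Si](C)(C)C(C)(C)C)cc2c(c(OCc3ccccc3)c1OCc1ccccc1)O[C@H](c1ccc(OCc3ccccc3)cc1)[C@H](OCc1ccccc1)[C@@H]2O[Si](C)(C)C(C)(C)C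
F8 | step 12 | 4,4'-bis-O-tert-butyldimethylsilyl ether of 15 | c1(-c2cc3c(c(O)c2O)O[C@H](c2ccc(O)cc2)[C@H](O)[C@H]3O[Si](C)(C)C(C)(C)C)cc2c(c(O)c1O)O[C@H](c1ccc(O)cc1)[C@H](O)[C@@H]2O[Si](C)(C)C(C)(C)C
A1 | alternative 1 | unit 1 (cis cyclic carbonate, benzyl ethers) bearing at C6 a 1-diazo-2-oxo-5,5-dimethoxypent-3-enyl chain | c6ccccc6COc1ccc([C@H]2Oc3c(cc(C(=[N+]=[N-])C(=O)/C=C/C(OC)OC)c(OCc6ccccc6)c3OCc6ccccc6)[C@@H](OC(=O)O7)[C@H]27)cc1
A2 | alternative 1 | di-tert-butoxyethyne | CC(C)(C)OC#COC(C)(C)C
A3 | alternative 1 | unit 1 joined at C6 to the new 2,3-di-tert-butoxy-4-hydroxy-5-(dimethoxymethyl)phenyl ring | c6ccccc6COc1ccc([C@H]2Oc3c(cc(-c4cc(C(OC)OC)c(O)c(OC(C)(C)C)c4OC(C)(C)C)c(OCc6ccccc6)c3OCc6ccccc6)[C@@H](OC(=O)O7)[C@H]27)cc1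
A4 | alternative 2 | 5,5'-dibromo-2,2',3,3'-tetrakis(benzyloxy)biphenyl-4,4'-diyl bis(acetonide-protected 2,3-dihydroxy-3-[4-(benzyloxy)phenyl]propanoate) | c1(-c2cc(Br)c(OC(=O)[C@H]9OC(C)(C)O[C@@H]9c8ccc(OCc6ccccc6)cc8)c(OCc6ccccc6)c2OCc6ccccc6)cc(Br)c(OC(=O)[C@H]9OC(C)(C)O[C@@H]9c8ccc(OCc6ccccc6)cc8)c(OCc6ccccc6)c1OCc6ccccc6
A5 | alternative 2 | biaryl bis(2-hydroxyaryl ketone) with acetonide-protected C2, C3 diols | c1(-c2cc(C(=O)[C@H]9OC(C)(C)O[C@@H]9c8ccc(OCc6ccccc6)cc8)c(O)c(OCc6ccccc6)c2OCc6ccccc6)cc(C(=O)[C@H]9OC(C)(C)O[C@@H]9c8ccc(OCc6ccccc6)cc8)c(O)c(OCc6ccccc6)c1OCc6ccccc6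
A6 | alternative 3 | 6,6'-linked bis(2,3-cis-flavan-3-ol) with C4 methylenes, O3 tert-butyl carbonate in unit 1 and O3' silyl ether in unit 2 | c6ccccc6COc1ccc([C@H]2Oc3c(cc(-c4cc5c(c(OCc6ccccc6)c4OCc6ccccc6)O[C@H](c4ccc(OCc6ccccc6)cc4)[C@H](O[Si](C)(C)C(C)(C)C)C5)c(OCc6ccccc6)c3OCc6ccccc6)C[C@H]2OC(=O)OC(C)(C)C)cc1
A7 | alternative 3 | dimer with cis cyclic carbonate in unit 1 and trans 4-acetate in unit 2 | c6ccccc6COc1ccc([C@H]2Oc3c(cc(-c4cc5c(c(OCc6ccccc6)c4OCc6ccccc6)O[C@H](c4ccc(OCc6ccccc6)cc4)[C@H](O[Si](C)(C)C(C)(C)C)[C@H]5OC(C)=O)c(OCc6ccccc6)c3OCc6ccccc6)[C@@H](OC(=O)O7)[C@H]27)cc1
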